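## Structural features

- The target is a 2,6-diaryl-3,7-dioxabicyclo[3.3.0]octane: two cis-fused tetrahydrofurans, ring A (C1–C2–O3–C4–C5) and ring B (C1–C5–C6–O7–C8), sharing the C1–C5 bond. C1 is the bridgehead with the acetate, C2 carries the guaiacyl group and C6 the veratryl group.
- Four contiguous stereocentres, C2, C1, C5 and C6, have the configuration (1S,2R,5R,6S). Both aryl groups lie on the convex face, and the C1 acetate is cis to H5.
- Fragile groups are the two benzylic C–O bonds at C2 and C6 on electron-rich rings (acid ionises them), the hindered tertiary acetate flanked by two ether oxygens (base or Lewis acid can move or expel it), and the free phenol.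
- The real difficulty is the fully substituted, oxygenated C1 between three stereocentres. Acylating a bridgehead tertiary alcohol late is unattractive, so the acetate is best present before the rings close.
- The key step exploits the fact that C1 and C5 each carry a CH2–O arm (C8 and C4). C5 can therefore be a radical released from a C4–C5 epoxide and tethered through C6–O7–C8 to a C1=C2 enol acetate. Once C1–C5 exists, the former epoxide oxygen on C4 sits five atoms from benzylic C2.
- Only C6 has to be set beforehand. The epoxide configuration at C5 is erased in the radical, and the enol acetate geometry is erased at C2.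
- C6 is (R) in the open-chain precursor and (S) in the bicycle with no change in space, because the oxirane carbon outranks the aryl group whereas ring carbon C5 does not.

## Logic of the disconnections

**20 ⇒ 19.** The O–Si bond of the phenol is cut. The phenol must be masked through a Grignard reagent, a sodium alkoxide, a lithium enolate, trivalent titanium and iodine. The forward step must free it without touching the tertiary acetate or the benzylic ethers, which calls for buffered fluoride.

**19 ⇒ 15.** C1–C5 and C2–O3 are cut. This removes both rings and three stereocentres (C1, C2, C5) and leaves an acyclic epoxy ether whose only controlling stereocentre is C6. The forward step must generate a C5 radical from the epoxide, add it to the acetoxy-bearing alkene carbon, and bring C2 to the cation level while the C1 acetate is still in place.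

**15 ⇒ 13.** The enol O–acyl bond is cut, leading back to a ketone with C1 as carbonyl carbon. The ketone has one strongly acidified α-position (benzylic C2), so the demand is regioselective and Z-selective O-acetylation of that enolate.

**13 ⇒ 11.** The C1=O group is traced to a C1=CH2 group. The carbonyl is thereby absent during the base-mediated ether formation, and α-halo ketone or diazo ketone chemistry is avoided. The oxidative cleavage must spare the epoxide and two electron-rich arenes.

**11 ⇒ 4 + 9.** The O7–C8 ether bond is cut, which splits the molecule into two fragments of similar size and places the C6 stereocentre in 4. The forward alkylation must outrun epoxide migration in the alkoxide of 4. Fragment 9 is a symmetric 2-substituted allyl electrophile, so direct and allylic substitution give the same product.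

**9 ⇒ 6 + 7, and 6 ⇒ 5.** The bond between the guaiacyl ring and C2 is cut, then the O–Si bond. This gives a commercial bromophenol and a commercial dichloride. The demand is mono-substitution of 7.

**4 ⇒ 3 ⇒ 1 + 2.** The epoxide oxygen is removed and then the C5–C6 bond is cut. A kinetic-resolution epoxidation of racemic 3 sets C6 and delivers the epoxide in one operation. It needs the tartrate enantiomer matched to the (S)-carbinol and a stop near half conversion.

## Other disconnections considered

**Alternative 1:** The cut is O7–C8, with the C1–O bond made by epoxide transposition.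
- Forward step: base would convert the C1–C2 epoxy diol A1 (hydroxyl on C8, free hydroxyl on C6, silyl ether on C4–O) by Payne rearrangement into the C1–C8 epoxide A2, with inversion at C1. The C6 alkoxide would then open A2 at C8 to give the ring B diol A3.
- In favour: the sequence is purely polar and stereospecific. C1 and C2 could be set by a reagent-controlled epoxidation of a primary allylic alcohol. On configurational control at C1 and C2 it is the equal of the chosen plan, and on mechanistic predictability it is the better.
- Against: A1 needs all four stereocentres before the step. The Payne equilibrium favours the more substituted epoxide A1 and is only drained by the cyclisation. The ring closure is strictly a 5-endo opening at the distal epoxide carbon, not a 5-exo one, and is inherently slow. The C6 alkoxide can instead attack benzylic C2 of A1, and the silyl group can migrate between the C4 and C6 oxygens.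
- Step economy: after A3, ring A must still be closed, the tertiary alcohol acetylated and the benzyl ether removed, against one step after the chosen key step.

**Alternative 2:** The cuts are C1–C2 and C4–C5.
- Forward step: CsF would turn the chloro silylmethyl ether A5 into the carbonyl ylide A6, which would add across the C1=C5 bond of the acetoxy butenolide A4 to give the lactone cycloadduct A7.
- In favour: it is the most convergent of the plans, forms two C–C bonds and ring A at once, and carries the acetate at C1 from the start, which equals the chosen plan. A concerted polar cycloaddition has no redox timing problem and is better in that respect. Cis fusion and approach anti to the C6 aryl group would be expected.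
- Against: the C6 hydrogen of A4 is a doubly activated γ-hydrogen of a butenolide, and fluoride is basic enough to threaten the only pre-set stereocentre. Exo/endo selectivity at C2 is open. A7 has C8 at the lactone level, so a carbonyl must be reduced to CH2 in the presence of a tertiary acetate and two benzylic ethers. That is likely to cost several steps and the acetate itself.
- Comparison: structurally it delivers the wrong oxidation level at C8, where the chosen plan delivers the target skeleton directly.

**Alternative 3:** The cut is C1–C2.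
- Forward step: irradiation of the ring B furan-3-one A8 would let the excited C1 carbonyl abstract the benzylic C2 hydrogen of the C5–CH2–O–CH2Ar chain through a seven-membered transition state. The 1,5-biradical would close to the bridgehead alcohol A9.
- In favour: δ-hydrogen abstraction with cyclisation of β-alkoxy ketones to tetrahydrofuran-3-ols is an established reaction type, which is a clear advantage over the chosen plan, whose key step is untested. Cis fusion is enforced. Only C5 and C6 are needed beforehand, and the trans arrangement is the thermodynamically preferred one.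
- Against: α-cleavage of an α-alkoxy ketone and photoreduction compete. The configuration at C2 is fixed in a biradical collapse with no obvious bias for the convex face. The step builds one ring where the chosen step builds two.
- Step economy: two steps follow A9, acetylation of a hindered bridgehead alcohol and hydrogenolysis of the benzyl ether beside two benzylic C–O bonds, against one after the chosen key step. On the number of stereocentres needed before the key step the chosen plan is better (one against two). On precedent alternative 3 is better.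

Key step: step 8

Assumption: D-(−)-diisopropyl tartrate is taken as the tartrate that epoxidises (S)-1-arylprop-2-en-1-ols fast and anti to the aryl group, by the usual facial rule of the titanium–tartrate epoxidation.

Assumption: the phenol is carried as its tri(propan-2-yl)silyl ether instead of a tert-butyldimethylsilyl ether, because an aryl silyl ether has to outlast the sodium alkoxide of step 5; the skeletons of 15 and 19 are otherwise unchanged.

## Route

Step 1
Reactants: 1 veratraldehyde (3,4-dimethoxybenzaldehyde); 2 vinylmagnesium bromide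
Product: 3 rac-1-(3,4-dimethoxyphenyl)prop-2-en-1-ol
Conditions: THF, 0 °C; aq NH4Cl
Reagents that add atoms: none
Why: Grignard 1,2-addition to an aryl aldehyde; the carbinol carbon (later C6) is formed racemic and is resolved in step 2.

Step 2
Reactants: 3 rac-1-(3,4-dimethoxyphenyl)prop-2-en-1-ol
Product: 4 (R)-(3,4-dimethoxyphenyl)[(S)-oxiran-2-yl]methanol
Conditions: Ti(OiPr)4 (1.0 equiv), D-(−)-diisopropyl tartrate (1.2 equiv), t-BuOOH (0.55 equiv), 4 Å molecular sieves, CH2Cl2, −20 °C
Reagents that add atoms: tert-butyl hydroperoxide, CC(C)(C)OO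
Why: Sharpless kinetic resolution by asymmetric epoxidation; the titanium–D-tartrate complex should epoxidise the (S)-enantiomer of 3 much faster than the (R)-enantiomer and deliver oxygen anti to the aryl group, which sets C6 and gives the erythro epoxide; the unreacted (R)-enantiomer of 3 is separated by chromatography.

Step 3
Reactants: 5 4-bromo-2-methoxyphenol
Product: 6 (4-bromo-2-methoxyphenoxy)tri(propan-2-yl)silane
Conditions: i-Pr3SiCl (1.1 equiv), imidazole (2 equiv), DMF, 20 °C
Reagents that add atoms: chlorotri(propan-2-yl)silane, CC(C)[Si](Cl)(C(C)C)C(C)C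
Why: Standard silylation of a phenol; the bulky silyl group is chosen for resistance to alkoxide and amide bases.

Step 4
Reactants: 6 (4-bromo-2-methoxyphenoxy)tri(propan-2-yl)silane; 7 3-chloro-2-(chloromethyl)prop-1-ene
Product: 9 {4-[2-(chloromethyl)prop-2-en-1-yl]-2-methoxyphenoxy}tri(propan-2-yl)silane, via arylmagnesium bromide 8 (not isolated)
Conditions: Mg, THF, 40 °C; then added to 7 (3 equiv), CuI (5 mol %), THF, −20 → 0 °C
Reagents that add atoms: none
Why: Grignard formation followed by copper-catalysed allylic substitution; direct and allylic attack on the symmetric dichloride give the same product, and the excess of 7 with inverse addition suppresses a second arylation.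

Step 5
Reactants: 4 (R)-(3,4-dimethoxyphenyl)[(S)-oxiran-2-yl]methanol; 9 {4-[2-(chloromethyl)prop-2-en-1-yl]-2-methoxyphenoxy}tri(propan-2-yl)silane
Product: 11 {4-[2-({(R)-(3,4-dimethoxyphenyl)[(S)-oxiran-2-yl]methoxy}methyl)prop-2-en-1-yl]-2-methoxyphenoxy}tri(propan-2-yl)silane, via sodium alkoxide 10 (not isolated)
Conditions: NaH (1.2 equiv), THF, 0 °C; 9 (1.2 equiv), Bu4NI (10 mol %), 0 → 20 °C
Reagents that add atoms: none
Why: Williamson ether synthesis forming O7–C8; in an aprotic solvent at low temperature with iodide catalysis the allylation should outrun epoxide migration, and no stereocentre is touched.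

Step 6
Reactants: 11 {4-[2-({(R)-(3,4-dimethoxyphenyl)[(S)-oxiran-2-yl]methoxy}methyl)prop-2-en-1-yl]-2-methoxyphenoxy}tri(propan-2-yl)silane
Product: 13 1-{(R)-(3,4-dimethoxyphenyl)[(S)-oxiran-2-yl]methoxy}-3-{3-methoxy-4-[tri(propan-2-yl)silyloxy]phenyl}propan-2-one, via vicinal diol 12 (not isolated)
Conditions: K2OsO4·2H2O (2 mol %), NaIO4 (4 equiv), 2,6-lutidine (2 equiv), dioxane–H2O (3:1), 20 °C
Reagents that add atoms: sodium periodate, [Na+].[O-]I(=O)(=O)=O (terminal oxidant; the carbonyl oxygen is passed on through the osmium oxo groups)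
Why: Lemieux–Johnson oxidation, dihydroxylation of the only alkene and periodate cleavage of the diol in one flask; the buffered neutral medium should leave the epoxide, the benzylic ether and the aryl silyl ether intact, and non-volatile osmate replaces OsO4.

Step 7
Reactants: 13 1-{(R)-(3,4-dimethoxyphenyl)[(S)-oxiran-2-yl]methoxy}-3-{3-methoxy-4-[tri(propan-2-yl)silyloxy]phenyl}propan-2-one
Product: 15 (Z)-3-{(R)-(3,4-dimethoxyphenyl)[(S)-oxiran-2-yl]methoxy}-1-{3-methoxy-4-[tri(propan-2-yl)silyloxy]phenyl}prop-1-en-2-yl acetate, via lithium Z-enolate 14 (not isolated)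
Conditions: LiN(SiMe3)2 (1.1 equiv), THF, −78 °C, 30 min; Ac2O (1.5 equiv), −78 → 0 °C
Reagents that add atoms: acetic anhydride, CC(=O)OC(C)=O
Why: Enolate O-acylation; the benzylic C2 hydrogens are far more acidic than the C8 hydrogens, the conjugated enolate should form with the aryl group cis to oxygen and away from the CH2O chain, and the hard anhydride should react at oxygen to give the Z-enol acetate.

Step 8
Reactants: 15 (Z)-3-{(R)-(3,4-dimethoxyphenyl)[(S)-oxiran-2-yl]methoxy}-1-{3-methoxy-4-[tri(propan-2-yl)silyloxy]phenyl}prop-1-en-2-yl acetate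
Product: 19 (1S,2R,5R,6S)-6-(3,4-dimethoxyphenyl)-2-{3-methoxy-4-[tri(propan-2-yl)silyloxy]phenyl}-3,7-dioxabicyclo[3.3.0]octan-1-yl acetate, via titanoxy C5 radical 16 (not isolated), via ring B benzylic radical 17 (not isolated), via benzylic iodide 18 (not isolated)
Conditions: Cp2TiCl (2.3 equiv, from Cp2TiCl2 and Mn dust, decanted), THF (0.02 M), 0 °C, 10 min; then I2 (2.5 equiv), −40 → 0 °C; aq Na2S2O3
Reagents that add atoms: none
Why: Proposed new method: Cp2TiCl (trivalent titanium) should transfer one electron to the epoxide of 15 and cleave the C5–O bond, giving radical 16 with a tetravalent titanium alkoxide on C4. Radical 16 should close ring B by 5-exo-trig attack on C1 of the enol acetate (C1–C5 bond), because the five-membered transition state and the benzylic stabilisation of radical 17 point the same way. Iodine should then convert 17, free or released from its weak and reversible pairing with Cp2TiCl, into benzylic iodide 18, whose ionisation to a para-silyloxy-stabilised cation lets the C4 alkoxide close ring A by 5-exo-tet attack at C2 (C2–O3 bond). The closest known reaction type is the Cp2TiCl-mediated radical cyclisation of epoxy cinnamyl ethers followed by iodine-induced closure to 2,6-diaryl-3,7-dioxabicyclo[3.3.0]octanes, extended here to an enol ester as acceptor. C5 and C1 are set in one chair-like transition state: the titanoxymethyl arm sits pseudo-equatorial and trans to the C6 aryl group, and the C1=C2 bond sits pseudo-equatorial, so C2 ends cis to the C4 arm and the acetate on the opposite face, the only arrangement that allows a cis-fused ring A. C2 is set in the cation-like closure, which places the aryl group on the convex face. The selectivity needed is oxidation at C2 before a second Cp2TiCl turns it into a benzyltitanium that would eliminate the C1 acetate. The hindered, electron-rich C2 radical without β-hydrogen, the small excess of Cp2TiCl, the low temperature and the early iodine quench are meant to secure this.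

Step 9
Reactants: 19 (1S,2R,5R,6S)-6-(3,4-dimethoxyphenyl)-2-{3-methoxy-4-[tri(propan-2-yl)silyloxy]phenyl}-3,7-dioxabicyclo[3.3.0]octan-1-yl acetate
Product: 20 (1S,2R,5R,6S)-6-(3,4-dimethoxyphenyl)-2-(4-hydroxy-3-methoxyphenyl)-3,7-dioxabicyclo[3.3.0]octan-1-yl acetate (CNP0107105.1)
Conditions: Bu4NF (1.2 equiv), AcOH (1.5 equiv), THF, 0 °C
Reagents that add atoms: none
Why: Fluoride cleavage of an aryl silyl ether; the acetic acid buffer keeps the phenol protonated, so neither acetyl transfer nor base-induced opening of the benzylic ethers should occur, and no stereocentre is touched.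

## Compound list

1 | veratraldehyde (3,4-dimethoxybenzaldehyde) | COc1ccc(C=O)cc1OC | starting material
2 | vinylmagnesium bromide | C=C[Mg]Br | starting material
3 | rac-1-(3,4-dimethoxyphenyl)prop-2-en-1-ol | COc1ccc(C(O)C=C)cc1OC | intermediate
4 | (R)-(3,4-dimethoxyphenyl)[(S)-oxiran-2-yl]methanol | COc1ccc([C@@H](O)[C@@H]2CO2)cc1OC | intermediate
5 | 4-bromo-2-methoxyphenol | COc1cc(Br)ccc1O | starting material
6 | (4-bromo-2-methoxyphenoxy)tri(propan-2-yl)silane | COc1cc(Br)ccc1O[Si](C(C)C)(C(C)C)C(C)C | intermediate
7 | 3-chloro-2-(chloromethyl)prop-1-ene | C=C(CCl)CCl | starting material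
8 | {3-methoxy-4-[tri(propan-2-yl)silyloxy]phenyl}magnesium bromide | COc1cc([Mg]Br)ccc1O[Si](C(C)C)(C(C)C)C(C)C | intermediate (not isolated)
9 | {4-[2-(chloromethyl)prop-2-en-1-yl]-2-methoxyphenoxy}tri(propan-2-yl)silane | COc1cc(CC(=C)CCl)ccc1O[Si](C(C)C)(C(C)C)C(C)C | intermediate
10 | sodium (R)-(3,4-dimethoxyphenyl)[(S)-oxiran-2-yl]methanolate | COc1ccc([C@@H]([O-])[C@@H]2CO2)cc1OC.[Na+] | intermediate (not isolated)
11 | {4-[2-({(R)-(3,4-dimethoxyphenyl)[(S)-oxiran-2-yl]methoxy}methyl)prop-2-en-1-yl]-2-methoxyphenoxy}tri(propan-2-yl)silane | COc1ccc([C@@H](OCC(=C)Cc2ccc(O[Si](C(C)C)(C(C)C)C(C)C)c(OC)c2)[C@@H]2CO2)cc1OC | intermediate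
12 | 2-({(R)-(3,4-dimethoxyphenyl)[(S)-oxiran-2-yl]methoxy}methyl)-3-{3-methoxy-4-[tri(propan-2-yl)silyloxy]phenyl}propane-1,2-diol (both configurations at the new carbinol) | COc1ccc([C@@H](OCC(O)(CO)Cc2ccc(O[Si](C(C)C)(C(C)C)C(C)C)c(OC)c2)[C@@H]2CO2)cc1OC | intermediate (not isolated)
13 | 1-{(R)-(3,4-dimethoxyphenyl)[(S)-oxiran-2-yl]methoxy}-3-{3-methoxy-4-[tri(propan-2-yl)silyloxy]phenyl}propan-2-one | COc1ccc([C@@H](OCC(=O)Cc2ccc(O[Si](C(C)C)(C(C)C)C(C)C)c(OC)c2)[C@@H]2CO2)cc1OC | intermediate
14 | lithium (Z)-enolate of 13 (benzylic enolate, aryl cis to oxygen) | COc1ccc([C@@H](OC/C([O-])=C/c2ccc(O[Si](C(C)C)(C(C)C)C(C)C)c(OC)c2)[C@@H]2CO2)cc1OC.[Li+] | intermediate (not isolated)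
15 | (Z)-3-{(R)-(3,4-dimethoxyphenyl)[(S)-oxiran-2-yl]methoxy}-1-{3-methoxy-4-[tri(propan-2-yl)silyloxy]phenyl}prop-1-en-2-yl acetate | COc1ccc([C@@H](OC/C(OC(C)=O)=C/c2ccc(O[Si](C(C)C)(C(C)C)C(C)C)c(OC)c2)[C@@H]2CO2)cc1OC | intermediate (key-step precursor)
16 | ring-opened C5 radical of 15 with a chlorobis(cyclopentadienyl)titanium alkoxide on C4 | COc1ccc([C@@H](OC/C(OC(C)=O)=C/c2ccc(O[Si](C(C)C)(C(C)C)C(C)C)c(OC)c2)[CH]CO[Ti](Cl)(C2C=CC=C2)C2C=CC=C2)cc1OC | intermediate (not isolated)
17 | ring B tetrahydrofuran with the C1 acetate, the C4 titanium alkoxide and the radical on benzylic C2 | COc1ccc([C@H]2OC[C@](OC(C)=O)([CH]c3ccc(O[Si](C(C)C)(C(C)C)C(C)C)c(OC)c3)[C@@H]2CO[Ti](Cl)(C2C=CC=C2)C2C=CC=C2)cc1OC | intermediate (not isolated)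
18 | ring B tetrahydrofuran with the C1 acetate, the C4 titanium alkoxide and iodine on benzylic C2 (either configuration at C2) | COc1ccc([C@H]2OC[C@](OC(C)=O)(C(I)c3ccc(O[Si](C(C)C)(C(C)C)C(C)C)c(OC)c3)[C@@H]2CO[Ti](Cl)(C2C=CC=C2)C2C=CC=C2)cc1OC | intermediate (not isolated)
19 | (1S,2R,5R,6S)-6-(3,4-dimethoxyphenyl)-2-{3-methoxy-4-[tri(propan-2-yl)silyloxy]phenyl}-3,7-dioxabicyclo[3.3.0]octan-1-yl acetate | COc1cc([C@H]2OC[C@@H]3[C@@H](c4ccc(OC)c(OC)c4)OC[C@]23OC(C)=O)ccc1O[Si](C(C)C)(C(C)C)C(C)C | intermediate (key-step product)
20 | (1S,2R,5R,6S)-6-(3,4-dimethoxyphenyl)-2-(4-hydroxy-3-methoxyphenyl)-3,7-dioxabicyclo[3.3.0]octan-1-yl acetate | COc1cc([C@H]2OC[C@@H]3[C@@H](c4ccc(OC)c(OC)c4)OC[C@]23OC(C)=O)ccc1O | target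

## Step count and least certain steps

Total: 9 steps. Longest linear sequence: 7 steps (steps 1, 2, 5, 6, 7, 8, 9).

**Step 8 (key step, proposed new method).**
- Most likely failure: loss of the C1 acetate by β-elimination once the C2 radical has been captured by a second equivalent of Cp2TiCl, before iodine arrives. β-Oxygenated alkyltitanium species collapse to alkenes readily, so this is a real race.
- Second failure: reduction of the C5 radical before it adds to the alkene, because attack on a fully substituted, acetoxy-bearing carbon is slower than attack on a cinnamyl ether.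
- Fallback (known reaction types only), from 4 back to 19:
  - O-propargylation of 4 (NaH, propargyl bromide, THF, 0 °C) gives (R)-(3,4-dimethoxyphenyl)[(S)-oxiran-2-yl]methyl prop-2-yn-1-yl ether F1.
  - Sonogashira coupling of F1 with 6 (PdCl2(PPh3)2, CuI, i-Pr2NH, 60 °C) gives the aryl alkyne F2.
  - Cp2TiCl effects the established 5-exo-dig radical cyclisation of epoxy propargyl ethers and gives the 4-arylidene tetrahydrofuran-3-methanol F3. This forms C1–C5 with the C6 aryl group trans to the C4 arm, and no oxygen sits β to the vinyl radical.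
  - Dimethyldioxirane (acetone, −20 °C) epoxidises C1=C2 on the face away from the C4 arm to the spiro-epoxide F4.
  - A trace of camphorsulfonic acid lets the C4 hydroxyl open F4 at benzylic C2, giving the bridgehead alcohol F5.
  - Acetylation (Ac2O, DMAP, Et3N) gives 19.

**Step 2.**
- Most likely failure: incomplete discrimination between the enantiomers of 3, and ionisation of the electron-rich benzylic carbinol or its epoxide on the Lewis-acidic titanium during the long reaction time that a monosubstituted alkene demands.
- Fallback, from 3 back to 4: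
  - Candida antarctica lipase B with vinyl acetate should acylate the (R)-enantiomer to (R)-1-(3,4-dimethoxyphenyl)prop-2-en-1-yl acetate F7 and leave (S)-1-(3,4-dimethoxyphenyl)prop-2-en-1-ol F6.
  - Hydroxyl-directed epoxidation of F6 with VO(acac)2 and t-BuOOH should give 4 together with some of its C5 epimer, (R)-(3,4-dimethoxyphenyl)[(R)-oxiran-2-yl]methanol F8.
  - F8 is removed by chromatography; it would in any case lead to the same C5 radical.

**Step 5.**
- Most likely failure: Payne-type migration of the epoxide in alkoxide 10 ahead of alkylation, which would put the allyl group on the wrong oxygen, and silyl transfer from the aryl ether to the alkoxide.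
- Fallback, from 4 back to 13 (replaces steps 5 and 6):
  - Methyl homovanillate is silylated (i-Pr3SiCl, imidazole) to methyl {3-methoxy-4-[tri(propan-2-yl)silyloxy]phenyl}acetate F9.
  - Trimethylsulfoxonium iodide and KOtBu convert F9 into the β-keto sulfoxonium ylide F10.
  - [Ir(cod)Cl]2-catalysed O–H insertion of F10 into 4 under neutral conditions forms the O7–C8 bond and gives 13 directly, with no alkoxide and no diazo compound.

**Step 7.**
- Most likely failure: enolisation toward C8, C-acetylation, or an E/Z mixture under kinetic lithium enolate conditions.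
- Fallback, from 13 back to 15:
  - Soft, equilibrating enolisation with Me3SiOTf and Et3N gives the conjugated (Z)-trimethylsilyl enol ether F11, which can be purified.
  - Cleavage of the enol O–Si bond with KOtBu at −78 °C and quenching with Ac2O in the same flask then gives 15.

## Further compounds

F1 | step 8 | (R)-(3,4-dimethoxyphenyl)[(S)-oxiran-2-yl]methyl prop-2-yn-1-yl ether | COc1ccc([C@@H](OCC#C)[C@@H]2CO2)cc1OC
F2 | step 8 | {4-[3-({(R)-(3,4-dimethoxyphenyl)[(S)-oxiran-2-yl]methoxy})prop-1-yn-1-yl]-2-methoxyphenoxy}tri(propan-2-yl)silane | COc1ccc([C@@H](OCC#Cc2ccc(O[Si](C(C)C)(C(C)C)C(C)C)c(OC)c2)[C@@H]2CO2)cc1OC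
F3 | step 8 | [(2S,3R)-2-(3,4-dimethoxyphenyl)-4-({3-methoxy-4-[tri(propan-2-yl)silyloxy]phenyl}methylidene)tetrahydrofuran-3-yl]methanol (alkene geometry not fixed) | COc1ccc([C@H]2OCC(=Cc3ccc(O[Si](C(C)C)(C(C)C)C(C)C)c(OC)c3)[C@@H]2CO)cc1OC
F4 | step 8 | spiro-epoxide of F3 across C1=C2, oxygen on the face away from the hydroxymethyl arm (either configuration at C2) | COc1ccc([C@H]2OC[C@@]3(OC3c3ccc(O[Si](C(C)C)(C(C)C)C(C)C)c(OC)c3)[C@@H]2CO)cc1OC
F5 | step 8 | (1S,2R,5R,6S)-6-(3,4-dimethoxyphenyl)-2-{3-methoxy-4-[tri(propan-2-yl)silyloxy]phenyl}-3,7-dioxabicyclo[3.3.0]octan-1-ol | COc1cc([C@H]2OC[C@@H]3[C@@H](c4ccc(OC)c(OC)c4)OC[C@]23O)ccc1O[Si](C(C)C)(C(C)C)C(C)C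
F6 | step 2 | (S)-1-(3,4-dimethoxyphenyl)prop-2-en-1-ol | COc1ccc([C@@H](O)C=C)cc1OC
F7 | step 2 | (R)-1-(3,4-dimethoxyphenyl)prop-2-en-1-yl acetate | COc1ccc([C@H](OC(C)=O)C=C)cc1OC
F8 | step 2 | (R)-(3,4-dimethoxyphenyl)[(R)-oxiran-2-yl]methanol | COc1ccc([C@@H](O)[C@H]2CO2)cc1OC
F9 | step 5 | methyl {3-methoxy-4-[tri(propan-2-yl)silyloxy]phenyl}acetate | COC(=O)Cc1ccc(O[Si](C(C)C)(C(C)C)C(C)C)c(OC)c1
F10 | step 5 | dimethylsulfoxonium 3-{3-methoxy-4-[tri(propan-2-yl)silyloxy]phenyl}-2-oxopropylide | COc1cc(CC(=O)C=S(C)(C)=O)ccc1O[Si](C(C)C)(C(C)C)C(C)C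
F11 | step 7 | (Z)-trimethylsilyl enol ether of 13 (aryl cis to the silyloxy group) | COc1ccc([C@@H](OC/C(O[Si](C)(C)C)=C/c2ccc(O[Si](C(C)C)(C(C)C)C(C)C)c(OC)c2)[C@@H]2CO2)cc1OC
A1 | alternative 1 | C1–C2 epoxy diol: [3-(4-benzyloxy-3-methoxyphenyl)-2-{1-(tert-butyldimethylsilyloxy)-3-(3,4-dimethoxyphenyl)-3-hydroxypropan-2-yl}oxiran-2-yl]methanol | COc1cc([C@H]2O[C@@]2(CO)[C@H](CO[Si](C)(C)C(C)(C)C)[C@H](O)c2ccc(OC)c(OC)c2)ccc1OCc1ccccc1
A2 | alternative 1 | rearranged C1–C8 epoxide: 1-(4-benzyloxy-3-methoxyphenyl)-1-hydroxymethyl-substituted 2,2-disubstituted oxirane with the C2 and C6 hydroxyls free | COc1cc([C@@H](O)[C@@]2(CO2)[C@H](CO[Si](C)(C)C(C)(C)C)[C@H](O)c2ccc(OC)c(OC)c2)ccc1OCc1ccccc1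
A3 | alternative 1 | ring B tetrahydrofuran with C1 tertiary and C2 benzylic hydroxyls and the C4 silyl ether | COc1cc([C@@H](O)[C@@]2(O)CO[C@H](c3ccc(OC)c(OC)c3)[C@H]2CO[Si](C)(C)C(C)(C)C)ccc1OCc1ccccc1
A4 | alternative 2 | (S)-3-acetoxy-5-(3,4-dimethoxyphenyl)furan-2(5H)-one | CC(=O)OC1=C[C@@H](c2ccc(OC)c(OC)c2)OC1=O
A5 | alternative 2 | 1-(benzyloxy)-4-{chloro[(trimethylsilyl)methoxy]methyl}-2-methoxybenzene | COc1cc(C(Cl)OC[Si](C)(C)C)ccc1OCc1ccccc1
A6 | alternative 2 | carbonyl ylide from A5, ArCH=O(+)–CH2(−) with Ar = 4-benzyloxy-3-methoxyphenyl | COc1cc(C=[O+][CH2-])ccc1OCc1ccccc1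
A7 | alternative 2 | 1-acetoxy-2-(4-benzyloxy-3-methoxyphenyl)-6-(3,4-dimethoxyphenyl)-3,7-dioxabicyclo[3.3.0]octan-8-one | COc1cc([C@H]2OC[C@@H]3[C@@H](c4ccc(OC)c(OC)c4)OC(=O)[C@]23OC(C)=O)ccc1OCc1ccccc1
A8 | alternative 3 | (4R,5S)-4-{[(4-benzyloxy-3-methoxyphenyl)methoxy]methyl}-5-(3,4-dimethoxyphenyl)dihydrofuran-3(2H)-one | COc1ccc([C@H]2OCC(=O)[C@@H]2COCc2ccc(OCc3ccccc3)c(OC)c2)cc1OC
A9 | alternative 3 | 2-(4-benzyloxy-3-methoxyphenyl)-6-(3,4-dimethoxyphenyl)-3,7-dioxabicyclo[3.3.0]octan-1-ol | COc1cc([C@H]2OC[C@@H]3[C@@H](c4ccc(OC)c(OC)c4)OC[C@]23O)ccc1OCc1ccccc1
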